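**Plan**

- Retrosynthetic cuts: the silylene on the 1,3-diol (3-OH / C4-CH2OH); the C8=C12 olefin, back to a C8 ketone; then C9–C11, between the ring carbon and the OCH2 carbon of 7-(chloromethoxy)coumarin. The decalin itself is traced to andrographolide by cutting away its butenolide side chain and its exocyclic methylene carbon.
- Enabling feature: the ether oxygen on C11 is 1,3 to C8 of ring B, and the exocyclic methylene on C8 is a masked ketone. C9 is therefore the α-carbon of a β-aryloxy ketone. In andrographolide C9 already carries a carbon that ozonolysis turns into a formyl group, which makes C9 the central carbon of a 1,3-dicarbonyl.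
- Forward order: dehydrate and protect andrographolide; ozonolyse both olefins (C–C cleavage) to the ring-B β-keto aldehyde; C-aryloxymethylate C9 (union of the two halves); expel the old formyl carbon by oxidation/decarboxylation; methylenate C8; deprotect. Rings A and B are never opened.
- Stereochemistry: C3, C4, C5 and C10 are carried unchanged from andrographolide. C9 is erased and re-set in step 7 by ketonisation of the C8–C9 enol on the face opposite the C10 methyl, which is also the thermodynamic (equatorial) outcome.
- Locants: drimane numbering (C11 on C9, C12 on C8, CH3 and CH2OH on C4, CH3 on C10); trivial names of andrographolide derivatives keep labdane locants.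

Key step: step 6

Remark: andrographolide (cheap, commercial) is taken as starting material because its decalin carries the same five stereocentres as the target (1R,4aS,5R,6R,8aS in naphthalene numbering, ent-drimane series); 5 is drawn as the keto aldehyde although it should exist largely as the chelated hydroxymethylene enol.

**Step 1**
Reactants: 1 andrographolide
Product: 2 14-deoxy-11,12-didehydroandrographolide
Conditions: neutral Al2O3, pyridine, reflux
Reagents that add atoms: none
Why: Alumina/pyridine-promoted vinylogous β-elimination (E1cB type) of the allylic lactone hydroxyl with a C11 hydrogen should give the conjugated (11E)-dienyl butenolide, which puts a C=C bond directly on C9 for the later cleavage; no decalin stereocentre is touched.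

**Step 2**
Reactants: 2 14-deoxy-11,12-didehydroandrographolide
Product: 3 3,19-O-(di-tert-butylsilanediyl)-14-deoxy-11,12-didehydroandrographolide
Conditions: t-Bu2Si(OTf)2, 2,6-lutidine, CH2Cl2, 0 °C
Reagents that add atoms: di-tert-butylsilyl bis(trifluoromethanesulfonate), CC(C)(C)[Si](OS(=O)(=O)C(F)(F)F)(OS(=O)(=O)C(F)(F)F)C(C)(C)C
Why: Double O-silylation of the syn 1,3-diol closes a six-membered dioxasilinane (cyclic silylene protection) that should withstand ozone, Lewis acids and chlorite and fall to fluoride at the end.

**Step 3**
Reactants: 3 silylene-protected dienyl butenolide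
Product: 5 silylene-protected ring-B β-keto aldehyde (C8 ketone / C9 formyl), via bis-ozonide 4 (not isolated)
Conditions: O3, CH2Cl2, −78 °C; N2 purge; then PPh3, −78 °C → rt
Reagents that add atoms: ozone, [O-][O+]=O
Why: Criegee ozonolysis of the exocyclic C8=CH2 bond and of the electron-richer CH=CH bond next to C9, followed by phosphine reduction of the ozonides, should excise the exocyclic carbon and the butenolide and leave a 1,3-dicarbonyl centred on C9; the ring stereocentres are not involved.

**Step 4**
Reactants: 6 umbelliferone; 7 chloromethyl methyl sulfide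
Product: 8 7-[(methylsulfanyl)methoxy]-2H-chromen-2-one
Conditions: K2CO3, NaI (cat.), DMF, rt
Reagents that add atoms: none
Why: Williamson-type SN2 O-alkylation of the phenoxide by the α-chloro sulfide, accelerated by iodide, should give the methylthiomethyl ether.

**Step 5**
Reactants: 8 7-[(methylsulfanyl)methoxy]-2H-chromen-2-one
Product: 9 7-(chloromethoxy)-2H-chromen-2-one
Conditions: SO2Cl2, CH2Cl2, 0 °C; volatiles removed, used crude
Reagents that add atoms: sulfuryl chloride, O=S(=O)(Cl)Cl
Why: Chlorinolysis of the O,S-acetal (S-chlorination, collapse to the aryloxymethyl cation, capture by chloride) is the standard route to aryl chloromethyl ethers and should leave the coumarin untouched at 0 °C.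

**Step 6**
Reactants: 5 ring-B β-keto aldehyde; 9 7-(chloromethoxy)-2H-chromen-2-one
Product: 11 C9-quaternary keto aldehyde bearing the coumarin-7-yloxymethyl group, via chlorotitanium enolate 10 (not isolated)
Conditions: TiCl4, i-Pr2NEt, CH2Cl2, −78 °C; then 9, −78 → 0 °C; aq. NH4Cl; used crude
Reagents that add atoms: none
Why: TiCl4 and the amine convert the enolised 1,3-dicarbonyl into the chelated chlorotitanium enolate 10, and Ti(IV) ionises the α-chloro ether 9 to an aryloxymethyl cation equivalent that is captured at C9, the only nucleophilic carbon, which forms the C9–C11 bond. The closest known reaction types are the alkoxymethylation of chlorotitanium enolates with benzyl chloromethyl ether and the classical formyl-activated alkylation of ketones. No ring is closed. The new quaternary centre at C9 should arise by attack on the face opposite the axial C10 methyl, but its configuration is without consequence because C9 becomes trigonal again in step 7, where the lasting configuration is set. The selectivities needed are C9 over C7 and C- over O-alkylation: the first is secured by the formyl group on C9 (the former C11 of andrographolide), the second by chelation of both oxygens to titanium and by the reversibility of any O-alkylation under Lewis-acidic conditions, C-alkylation being irreversible. The silylene, the coumarin lactone and the non-enolisable product should tolerate TiCl4 at low temperature.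

**Step 7**
Reactants: 11 C9-quaternary keto aldehyde
Product: 14 β-aryloxy ketone (C9–H trans and C9–CH2OAr cis to the C10 methyl), via β-keto acid 12 (not isolated), via enol 13 (not isolated)
Conditions: NaClO2, NaH2PO4, 2-methyl-2-butene, t-BuOH/H2O, 0 °C → rt; then toluene, 80 °C
Reagents that add atoms: none
Why: Pinnick oxidation of the non-enolisable aldehyde to the β-keto acid 12, decarboxylation through the six-membered transition state to the neutral enol 13, and ketonisation by axial protonation of C9 on the face opposite the C10 methyl should place the CH2OAr group equatorial and cis to that methyl (also the more stable epimer), while the acidic, enolate-free medium should suppress E1cB loss of the aryloxide.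

**Step 8**
Reactants: 14 β-aryloxy ketone
Product: 15 silylene-protected target
Conditions: Zn, CH2Br2, TiCl4, THF, −40 → 5 °C (reagent aged); then 14, CH2Cl2, 0 °C → rt
Reagents that add atoms: dibromomethane, BrCBr
Why: Takai–Lombardo methylenation with the gem-dizinc/titanium reagent is non-basic, so the C9 stereocentre α to the ketone and the β-aryloxy group should survive, and it attacks ketones in preference to the coumarin lactone.

**Step 9**
Reactants: 15 silylene-protected target
Product: 16 target, 7-{[(1R,4aS,5R,6R,8aS)-6-hydroxy-5-(hydroxymethyl)-5,8a-dimethyl-2-methylidenedecahydronaphthalen-1-yl]methoxy}-2H-chromen-2-one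
Conditions: HF·pyridine, THF, 0 °C → rt
Reagents that add atoms: none
Why: Fluoride cleaves both Si–O bonds of the silylene (strong Si–F bonds) under conditions that should not affect the exocyclic alkene, the aryl alkyl ether or the lactone, and no stereocentre is involved.

**Compound list**

1 | andrographolide | C=C1CC[C@@H]2[C@](C)(CO)[C@H](O)CC[C@@]2(C)[C@@H]1C/C=C3/C(=O)OC[C@H]3O | starting material
2 | 14-deoxy-11,12-didehydroandrographolide ((11E)-dienyl butenolide, free 3,19-diol) | C=C1CC[C@@H]2[C@](C)(CO)[C@H](O)CC[C@@]2(C)[C@@H]1/C=C/C3=CCOC3=O | intermediate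
3 | 3,19-O-(di-tert-butylsilanediyl)-14-deoxy-11,12-didehydroandrographolide | C=C1CC[C@@H]2[C@](C)(CO[Si](C(C)(C)C)(C(C)(C)C)O4)[C@H]4CC[C@@]2(C)[C@@H]1/C=C/C3=CCOC3=O | intermediate
4 | bis-ozonide of 3 (1,2,4-trioxolanes across C8=CH2 and across the CH=CH next to C9; epimers at the new acetal carbons) | C1OOC2(O1)CC[C@@H]3[C@](C)(CO[Si](C(C)(C)C)(C(C)(C)C)O4)[C@H]4CC[C@@]3(C)[C@@H]2C5OOC(O5)C6=CCOC6=O | intermediate (not isolated)
5 | silylene-protected ring-B β-keto aldehyde: C8 ketone, C9–CHO cis to the C10 methyl (largely as the hydroxymethylene enol) | O=C1CC[C@@H]2[C@](C)(CO[Si](C(C)(C)C)(C(C)(C)C)O4)[C@H]4CC[C@@]2(C)[C@@H]1C=O | intermediate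
6 | umbelliferone (7-hydroxy-2H-chromen-2-one) | Oc1ccc2ccc(=O)oc2c1 | starting material
7 | chloromethyl methyl sulfide | CSCCl | starting material
8 | 7-[(methylsulfanyl)methoxy]-2H-chromen-2-one | CSCOc1ccc2ccc(=O)oc2c1 | intermediate
9 | 7-(chloromethoxy)-2H-chromen-2-one | ClCOc1ccc2ccc(=O)oc2c1 | intermediate
10 | chlorotitanium enolate of 5 (O–TiCl3 on the former formyl oxygen, cis to and chelated by the C8 carbonyl) | O=C1CC[C@@H]2[C@](C)(CO[Si](C(C)(C)C)(C(C)(C)C)O4)[C@H]4CC[C@@]2(C)/C1=C/O[Ti](Cl)(Cl)Cl | intermediate (not isolated)
11 | C9-quaternary keto aldehyde: C9 bears CHO (cis to the C10 methyl) and CH2O-coumarin-7-yl (trans); expected major epimer | O=C1CC[C@@H]2[C@](C)(CO[Si](C(C)(C)C)(C(C)(C)C)O4)[C@H]4CC[C@@]2(C)[C@]1(COc5ccc6ccc(=O)oc6c5)C=O | intermediate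
12 | β-keto acid from 11 (CO2H in place of CHO) | O=C1CC[C@@H]2[C@](C)(CO[Si](C(C)(C)C)(C(C)(C)C)O4)[C@H]4CC[C@@]2(C)[C@]1(COc5ccc6ccc(=O)oc6c5)C(=O)O | intermediate (not isolated)
13 | C8–C9 enol carrying CH2O-coumarin-7-yl on C9 | OC=1CC[C@@H]2[C@](C)(CO[Si](C(C)(C)C)(C(C)(C)C)O4)[C@H]4CC[C@@]2(C)C=1COc5ccc6ccc(=O)oc6c5 | intermediate (not isolated)
14 | silylene-protected 8-oxo-12-nor ketone: C9–H trans, C9–CH2O-coumarin-7-yl cis to the C10 methyl | O=C1CC[C@@H]2[C@](C)(CO[Si](C(C)(C)C)(C(C)(C)C)O4)[C@H]4CC[C@@]2(C)[C@@H]1COc5ccc6ccc(=O)oc6c5 | intermediate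
15 | silylene-protected target (exocyclic methylene on C8) | C=C1CC[C@@H]2[C@](C)(CO[Si](C(C)(C)C)(C(C)(C)C)O4)[C@H]4CC[C@@]2(C)[C@@H]1COc5ccc6ccc(=O)oc6c5 | intermediate
16 | target: 3-OH, C4-CH2OH, C9-CH2OAr and C10-CH3 on one face; H-5, H-9 and C4-CH3 on the other | C=C1CC[C@@H]2[C@](C)(CO)[C@H](O)CC[C@@]2(C)[C@@H]1COc1ccc2ccc(=O)oc2c1 | target

**Step count and risks**

Total: 9 steps. Longest linear sequence: 7 steps (1, 2, 3, 6, 7, 8, 9 from andrographolide); steps 4 and 5 prepare the electrophile.

Steps most likely to fail:

- **Step 6.** C-alkylation at the fully substituted, neopentyl C9 may lose to O-alkylation of the formyl oxygen or to Lewis-acid-induced self-condensation of the chloromethyl ether. The fallback sets out from 5 and returns at 14. Deformylative α-bromination of the enol of 5 (NBS, aqueous THF) should give the 9-bromo-8-ketone F1. Zinc and TMSCl in MeCN should turn it regiospecifically into the C8–C9 trimethylsilyl enol ether F2. ZnBr2-catalysed Mukaiyama-type alkylation of F2 with 9 in CH2Cl2 would form the same C9–C11 bond without a quaternary centre; attack opposite the C10 methyl is expected to give mainly the axial C9 epimer F3 of 14. Catalytic TsOH in CH2Cl2 should then equilibrate F3 through the enol to the equatorial isomer 14.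

- **Step 7.** Once the activating carbon is lost, the aryloxide may be expelled from the C9 enol(ate) by β-elimination, or C9 may be protonated on the wrong face. The fallback sets out from 11 and returns at 14, and relies on thermodynamic instead of kinetic control. K2CO3 in THF containing a little water should remove the formyl group by retro-Claisen cleavage. Any enolate that sheds the aryloxide gives the exo-methylene ketone F4 together with 6. These recombine by reversible base-catalysed oxa-Michael addition (in the same flask, or after isolation with catalytic DBU in MeCN), and protonation of the resulting enolate should deliver the equatorial ketone 14.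

- **Step 8.** The gem-dimetallic reagent may add slowly to the hindered ketone, with competing enolisation, epimerisation at C9 or β-elimination of the aryloxide. The fallback sets out from 5 and returns at 15; it makes the aryl ether last, when no ketone is left. Alkylation of the titanium enolate 10 with 4-methoxybenzyl chloromethyl ether should give the quaternary keto aldehyde F5. Deformylation with K2CO3 in MeOH (an alkoxide is a poor leaving group, so base is tolerated) should give the β-(4-methoxybenzyloxy) ketone F6. Wittig methylenation (Ph3P=CH2, THF) should give the exocyclic alkene F7. DDQ in wet CH2Cl2 should free the primary alcohol F8, and Mitsunobu etherification with 6 (PPh3, DIAD, THF) should give 15.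

**Further compounds**

F1 | step 6 | silylene-protected 9-bromo-8-oxo-11,12-dinor ketone (C9 epimers) | O=C1CC[C@@H]2[C@](C)(CO[Si](C(C)(C)C)(C(C)(C)C)O4)[C@H]4CC[C@@]2(C)C1Br
F2 | step 6 | C8–C9 trimethylsilyl enol ether of the 11,12-dinor ketone | C[Si](C)(C)OC=1CC[C@@H]2[C@](C)(CO[Si](C(C)(C)C)(C(C)(C)C)O4)[C@H]4CC[C@@]2(C)C=1
F3 | step 6 | C9 epimer of 14 (CH2OAr trans to the C10 methyl, axial) | O=C1CC[C@@H]2[C@](C)(CO[Si](C(C)(C)C)(C(C)(C)C)O4)[C@H]4CC[C@@]2(C)[C@H]1COc5ccc6ccc(=O)oc6c5
F4 | step 7 | silylene-protected 9-methylidene-8-ketone (exo-methylene ketone) | O=C1CC[C@@H]2[C@](C)(CO[Si](C(C)(C)C)(C(C)(C)C)O4)[C@H]4CC[C@@]2(C)C1=C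
F5 | step 8 | C9-quaternary keto aldehyde bearing CH2O-(4-methoxybenzyl) | O=C1CC[C@@H]2[C@](C)(CO[Si](C(C)(C)C)(C(C)(C)C)O4)[C@H]4CC[C@@]2(C)[C@]1(COCc5ccc(OC)cc5)C=O
F6 | step 8 | 8-ketone with C9–CH2O-(4-methoxybenzyl) cis to the C10 methyl | O=C1CC[C@@H]2[C@](C)(CO[Si](C(C)(C)C)(C(C)(C)C)O4)[C@H]4CC[C@@]2(C)[C@@H]1COCc5ccc(OC)cc5
F7 | step 8 | exocyclic alkene with C9–CH2O-(4-methoxybenzyl) | C=C1CC[C@@H]2[C@](C)(CO[Si](C(C)(C)C)(C(C)(C)C)O4)[C@H]4CC[C@@]2(C)[C@@H]1COCc5ccc(OC)cc5
F8 | step 8 | silylene-protected C11 primary alcohol (exocyclic methylene on C8) | C=C1CC[C@@H]2[C@](C)(CO[Si](C(C)(C)C)(C(C)(C)C)O4)[C@H]4CC[C@@]2(C)[C@@H]1CO
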